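The diaryl ether is cut back to a cyclohexanone. Ring A is carried saturated and is joined through oxygen to the fully brominated ring B (C1' ether oxygen, C3', C4', C5' bromine, C6' oxygen capped as a methyl ether) by alkylation at sp3 carbon. The precursor is racemic 2-(3,4,5-tribromo-2-methoxyphenoxy)cyclohexan-1-one. One bromine treatment then dehydrogenates the ketone ring to a phenol and installs both ring A bromines. The step exploits the fact that ring A carries bromine only at C2 and C4, ortho and para to the C1 hydroxyl, while C6 holds the ether oxygen, so the newly formed hydroxyl directs both C–Br bonds.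

Key step: step 5

Remark: the target has no stereocentre, so the requested single enantiomer is taken to be the achiral compound itself; ring A is numbered from its hydroxyl carbon (C1) and ring B from its ether carbon (C1').

Step 1
Reactants: 1 2-(benzyloxy)phenol
Product: 4 6-(benzyloxy)-2,3,4-tribromophenol, via 2-(benzyloxy)-4-bromophenol 2 (not isolated), via 2-(benzyloxy)-4,6-dibromophenol 3 (not isolated)
Conditions: Br2 (3.1 equiv), NaOAc (3.5 equiv), AcOH, rt → 40 °C, dark
Reagents that add atoms: bromine, BrBr
Why: Electrophilic aromatic bromination in which the free hydroxyl directs bromine to its para and ortho carbons and the benzyloxy group to its para carbon, leaving only the C–H between OBn and Br, while the acetate buffer keeps HBr from cleaving the benzyl ether.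

Step 2
Reactants: 4 6-(benzyloxy)-2,3,4-tribromophenol
Product: 5 1-(benzyloxy)-3,4,5-tribromo-2-methoxybenzene
Conditions: MeI (1.5 equiv), K2CO3 (2 equiv), DMF, rt
Reagents that add atoms: iodomethane, CI
Why: Williamson O-methylation (SN2) of the acidic, bromine-flanked phenoxide, the only nucleophilic site in the molecule.

Step 3
Reactants: 5 1-(benzyloxy)-3,4,5-tribromo-2-methoxybenzene
Product: 6 3,4,5-tribromo-2-methoxyphenol
Conditions: BCl3 (2 equiv), pentamethylbenzene (3 equiv), CH2Cl2, −78 °C; MeOH then H2O
Reagents that add atoms: none
Why: Lewis-acid debenzylation in which BCl3 ionises the benzyl–oxygen bond at low temperature and pentamethylbenzene traps the benzyl cation by Friedel–Crafts alkylation, conditions that should leave the aryl methyl ether and the aryl bromides untouched.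

Step 4
Reactants: 6 3,4,5-tribromo-2-methoxyphenol; 7 2-chlorocyclohexanone (racemic)
Product: 8 2-(3,4,5-tribromo-2-methoxyphenoxy)cyclohexan-1-one (racemic)
Conditions: K2CO3 (2 equiv), DMF, 50 °C
Reagents that add atoms: none
Why: Williamson-type SN2 alkylation of the phenoxide at the carbonyl-activated α-carbon of an α-chloro ketone, in which the weakly basic tribromophenoxide should disfavour Favorskii and aldol side paths and the new stereocentre is formed racemic, which is irrelevant because it later becomes aromatic.

Step 5
Reactants: 8 2-(3,4,5-tribromo-2-methoxyphenoxy)cyclohexan-1-one (racemic)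
Product: 13 2,4-dibromo-6-(3,4,5-tribromo-2-methoxyphenoxy)phenol, via 2,6-dibromo ketone 9 (not isolated), via 6-bromo enone 10 (not isolated), via 2-aryloxyphenol 11 (not isolated), via 4-bromo-2-aryloxyphenol 12 (not isolated)
Conditions: Br2 (2.1 equiv), AcOH, rt → 80 °C, N2 sweep; cool to rt, Br2 (2.1 equiv)
Reagents that add atoms: bromine, BrBr
Why: Acid-catalysed enolisation should deliver bromine to both α-carbons of the ketone (9); the tertiary α-bromo aryl ether then ionises and loses HBr to enone 10, and a second loss of HBr across C6–C5 followed by a proton shift gives phenol 11, in which ketone C1, C2 and C6 have become ring A C1, C6 and C2. The closest known reaction type is the bromine- or copper(II) bromide-mediated dehydrogenation of cyclohexanones and cyclohexenones to phenols and bromophenols, here followed in the same flask by electrophilic aromatic bromination (11 → 12 → 13). No ring is closed and no stereocentre is created; the racemic centre of 8 becomes the sp2 carbon C6. The step needs bromination of ring A at C4 and C2 only, and the substrate secures this because the new C1 hydroxyl directs para and ortho, C6 is blocked by the aryloxy group, and any bromine still on the former α'-carbon at the moment of aromatisation already sits at C2. Ring B should stay untouched because its single C–H (C2') lies between oxygen and bromine on a ring deactivated by three bromines, and its methyl cap keeps the C6' oxygen from forming a hemiketal with the ketone. Dosing bromine in two portions of about two equivalents leaves no reagent for a third ring A bromination at C3 or C5.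

Step 6
Reactants: 13 2,4-dibromo-6-(3,4,5-tribromo-2-methoxyphenoxy)phenol
Product: 14 2,3,4-tribromo-6-(3,5-dibromo-2-hydroxyphenoxy)phenol
Conditions: BBr3 (3 equiv), CH2Cl2, −78 °C → rt; H2O
Reagents that add atoms: none
Why: Lewis-acid O-demethylation in which BBr3 coordinates the methoxy oxygen and bromide removes the methyl group by SN2, a process that should spare the diaryl ether and all five aryl C–Br bonds and release the second hydroxyl on aqueous work-up.

Compound list
1 | 2-(benzyloxy)phenol | Oc1ccccc1OCc1ccccc1 | starting material
2 | 2-(benzyloxy)-4-bromophenol | Oc1ccc(Br)cc1OCc1ccccc1 | intermediate (not isolated)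
3 | 2-(benzyloxy)-4,6-dibromophenol | Oc1c(Br)cc(Br)cc1OCc1ccccc1 | intermediate (not isolated)
4 | 6-(benzyloxy)-2,3,4-tribromophenol | Oc1c(Br)c(Br)c(Br)cc1OCc1ccccc1 | intermediate
5 | 1-(benzyloxy)-3,4,5-tribromo-2-methoxybenzene | COc1c(Br)c(Br)c(Br)cc1OCc1ccccc1 | intermediate
6 | 3,4,5-tribromo-2-methoxyphenol | COc1c(Br)c(Br)c(Br)cc1O | intermediate
7 | 2-chlorocyclohexanone (racemic) | O=C1CCCCC1Cl | starting material
8 | 2-(3,4,5-tribromo-2-methoxyphenoxy)cyclohexan-1-one (racemic) | O=C1CCCCC1Oc1cc(Br)c(Br)c(Br)c1OC | intermediate
9 | 2,6-dibromo-2-(3,4,5-tribromo-2-methoxyphenoxy)cyclohexan-1-one (racemic mixture of diastereomers) | O=C1C(Br)CCCC1(Br)Oc1cc(Br)c(Br)c(Br)c1OC | intermediate (not isolated)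
10 | 6-bromo-2-(3,4,5-tribromo-2-methoxyphenoxy)cyclohex-2-en-1-one (racemic) | O=C1C(Br)CCC=C1Oc1cc(Br)c(Br)c(Br)c1OC | intermediate (not isolated)
11 | 2-(3,4,5-tribromo-2-methoxyphenoxy)phenol | COc1c(Br)c(Br)c(Br)cc1Oc1ccccc1O | intermediate (not isolated)
12 | 4-bromo-2-(3,4,5-tribromo-2-methoxyphenoxy)phenol | COc1c(Br)c(Br)c(Br)cc1Oc1cc(Br)ccc1O | intermediate (not isolated)
13 | 2,4-dibromo-6-(3,4,5-tribromo-2-methoxyphenoxy)phenol | COc1c(Br)c(Br)c(Br)cc1Oc1cc(Br)cc(Br)c1O | intermediate
14 | 2,3,4-tribromo-6-(3,5-dibromo-2-hydroxyphenoxy)phenol (achiral) | Oc1c(Br)cc(Br)cc1Oc1cc(Br)c(Br)c(Br)c1O | target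

Total step count: 6
Longest linear sequence: 6 steps (1 → 4 → 5 → 6 → 8 → 13 → 14)

Steps most likely to fail

Step 5. Several processes could divert the key step:
- acid-promoted loss of the aryloxy group, by bromide displacement at the α-carbon or collapse of the α-bromo ether;
- incomplete dehydrobromination that leaves α-bromo ketones;
- addition of bromine to the enol-ether double bond of the enone, which would put bromine at ring A C5;
- over-bromination.

The fallback abandons the cyclohexanone surrogate and sets out from 6. Chan–Lam O-arylation of 6 with commercial 2-methoxyphenylboronic acid (Cu(OAc)2, pyridine, 4 Å sieves, CH2Cl2, air, rt; copper(II) at room temperature should not engage the aryl bromides) should give 1,2,3-tribromo-4-methoxy-5-(2-methoxyphenoxy)benzene F1. BBr3 in CH2Cl2 would then cleave both methyl ethers to 2,3,4-tribromo-6-(2-hydroxyphenoxy)phenol F2. Bromine (2 equiv, AcOH, rt) should brominate only ring A, para and ortho to its hydroxyl, since the one C–H of ring B is meta to its hydroxyl on a tribrominated ring. The fallback comes back to the route at target 14.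

Step 4. Base-induced dehydrochlorination, Favorskii rearrangement or self-condensation of the chloro ketone could outrun a slow SN2 reaction of the electron-poor phenoxide. The fallback sets out from 6. Heating 6 with commercial cyclohexene oxide and catalytic K2CO3 in DMF (about 100 °C) should open the epoxide anti to give trans-2-(3,4,5-tribromo-2-methoxyphenoxy)cyclohexan-1-ol F3 (racemic). Dess–Martin oxidation in CH2Cl2 would then return the route to 8.

Step 1. The benzyl ether could be lost by acidolysis if buffering is insufficient, the third bromination at the doubly flanked carbon could stall, or bromine could enter ortho to the benzyloxy group. The fallback avoids the benzyl group and starts from commercial 2-methoxyphenol (guaiacol). Tribromination (Br2, 3 equiv, AcOH) should give 2,3,4-tribromo-6-methoxyphenol F4, and BBr3 demethylation would give 3,4,5-tribromobenzene-1,2-diol F5. Mono-methylation with one equivalent each of MeI and Li2CO3 in DMF should favour the more acidic, bromine-flanked hydroxyl; the regioisomer would be removed by chromatography. The fallback comes back to the route at 6, bypassing steps 2 and 3.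

Further compounds
F1 | step 5 | 1,2,3-tribromo-4-methoxy-5-(2-methoxyphenoxy)benzene | COc1ccccc1Oc1cc(Br)c(Br)c(Br)c1OC
F2 | step 5 | 2,3,4-tribromo-6-(2-hydroxyphenoxy)phenol | Oc1ccccc1Oc1cc(Br)c(Br)c(Br)c1O
F3 | step 4 | trans-2-(3,4,5-tribromo-2-methoxyphenoxy)cyclohexan-1-ol (racemic, one enantiomer drawn) | O[C@@H]1CCCC[C@H]1Oc1cc(Br)c(Br)c(Br)c1OC
F4 | step 1 | 2,3,4-tribromo-6-methoxyphenol | COc1cc(Br)c(Br)c(Br)c1O
F5 | step 1 | 3,4,5-tribromobenzene-1,2-diol | Oc1cc(Br)c(Br)c(Br)c1O
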